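## Structural features

The target (26) is a germacranolide: a ten-membered carbocycle C1–C10 with two trisubstituted ring alkenes in a 1,5-relationship, Z at C1=C10 (methyl C14 on C10) and E at C4=C5 (methyl C15 on C4). An α-methylene-γ-butyrolactone is cis-fused across C6–C7 (ring oxygen on C6, C11=C13 and the C12 carbonyl on C7). C6, C7, C8 and C9 are four contiguous stereocentres (6S,7R,8R,9R): the lactone oxygen and C11 are syn, the free C8 hydroxyl is anti to C11, and the C9 acyloxy group is anti to the C8 hydroxyl (threo). The C9 ester is a (2S,3S)-2,3-epoxy-2-methylbutanoate (epoxyangelate), which adds two stereocentres that the ring cannot control. The fragile groups are the methylene lactone (conjugate addition), the 1,5-diene (Cope rearrangement, acid-triggered transannular cyclisation), the epoxide, the vicinal hydroxy ester (acyl migration O9 to O8) and the allylic C6–O and C9–O bonds. The real difficulty is a medium ring with two geometrically defined trisubstituted alkenes next to an oxygenated stereotetrad. The key step uses the fact that C1=C10 and C4=C5 are what results when a cyclohexene C5=C10 and a cyclobutene C1=C4 exchange partners. Rejoining C1–C4 and C5–C10 gives a bicyclo[2.2.0]hexane (C1, C2, C3, C4, C5, C10) fused to a six-membered ring C5–C10. That ring, with its C14 methyl, C9 oxygen and the three-carbon unit C11–C13 on C7, is the carvone skeleton.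

## Logic of the disconnections

26 ⇒ 25. Only the O8–Si bond is cut. O8 stays masked until the lactone is closed, because a free O8 could capture C12 as a 12,8-lactone or accept the acyl group from O9. The forward step must remove a hindered silyl ether without base (methylene lactone, acyl migration) and without strong acid (diene, epoxide).

25 ⇒ 22. The lactone C12–O6 bond is cut and C12 is lowered to the carbinol level, giving a 2-methylene-1,4-diol. The Michael acceptor is thereby absent from every earlier step. The forward oxidant must pick the primary allylic O12 carbinol over the secondary O6 carbinol, which is itself allylic to C4=C5; for this reason an oxoammonium oxidation is planned, not MnO2.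

22 ⇒ 21 ⇒ 20 + 6. The O6–Si and O12–Si bonds and then the ester bond O9–C(=O) are cut. This separates the side chain with its two stereocentres (6) from the ring, so the epoxide configuration is set on a five-carbon fragment. The forward demands are an acylation of a hindered allylic alcohol with a tertiary glycidic acid, and silyl groups on O6/O12 that leave before the one on O8; hence triethylsilyl on O6/O12 and tert-butyldimethylsilyl on O8, not three like groups.

20 ⇒ 19. The C9–H bond is cut, returning the C9 ketone, which is needed for the ring expansion and comes from the carvone carbonyl. The forward reduction must be 1,2-selective and deliver hydride to the face that gives the 8,9-threo product.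

19 ⇒ 18. This is the strategic cut, read backwards as joining C1 to C4 and C5 to C10. The ten-membered ring with its Z and E alkenes collapses to a rigid tricycle whose six-membered ring holds C6, C7 and C8. The forward thermolysis must cleave C5–C10 and not C2–C3, must choose the chair diyl that gives Z at C1=C10 and E at C4=C5, and must stop before the Cope rearrangement.

18 ⇒ 17 ⇒ 16. The O8–Si bond and then the C8–O bond are cut. The C8 oxygen is placed before ring expansion because the tricyclic ketone has a single possible enolate (C10 is quaternary) and a rigid ring on which the C7 side chain directs the oxidant anti. The same oxidation on the ten-membered dienone would require enolate chemistry on a flexible, base-sensitive ring.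

16 ⇒ 15 + 2. The C5–C4 and C10–C1 bonds are cut, giving an enone and a cyclobutene. The forward photocycloaddition must be head-to-tail (methyl-bearing alkene carbon on C5) and cis-fused at C5–C10. Its facial sense does not matter for the route, because all four cyclobutane stereocentres are erased in the key step.

15 ⇒ 14 ⇒ 13 ⇒ 12. The O–Si bonds are cut, then the C6–O bond with inversion. Electrophilic oxygen enters the dienol ether anti to the C7 side chain, whereas the cis-fused lactone needs O6 syn to it, so an SN2 inversion at C6 is built in at the monocyclic stage, where it is cheapest.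

12 ⇒ 10 ⇒ 9. The C6–O bond is cut (γ-oxidation of the enone through its linear silyl dienol ether). The forward steps demand γ-deprotonation, not α′-deprotonation, and attack of the oxidant at the diene terminus.

9 ⇒ 8 ⇒ 7. The C12–O and then the C12–Cl bond are cut, back to 7, which supplies C5–C10, C14, C11–C13 and the C7 stereocentre. The acetate on O12 is carried until it can be removed together with the C6 ester.

2 ⇒ 1 is a double-bond isomerisation, with no skeletal bond cut. 6 ⇒ 5 ⇒ 4 ⇒ 3 cuts the epoxide C–O bonds and adjusts the oxidation level of C1′. The Z geometry of 3 becomes the cis relationship of the carboxyl carbon and the C3′ methyl, and the absolute configuration is set by a reagent-controlled epoxidation of the allylic alcohol.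

## Other disconnections considered

Alternative 1: The cut is C7–C11 together with the C8–O bond, and the C12 carbonyl oxygen is added afterwards. In the forward step Bu3SnH under air turns a 2-bromoallyl ether on O6 into a vinyl radical that closes 5-exo onto C7 of a Z C7=C8 ring alkene. That alkene would come from ring-closing metathesis, for example with second-generation Grubbs catalyst. The C8 radical is trapped by O2 and the hydroperoxide is reduced, giving A1. Allylic oxidation of the ether CH2 (C12) would then give 26.
- In its favour: one operation forms C7–C11, the cis ring fusion (a 5-exo closure onto a ring alkene can only be cis) and the C8 oxygen. Oxygen should enter anti to the new C7–C11 bond, which is the relationship 26 needs. The C9 ester can already be in place.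
- Against it here: the ring must first be closed by metathesis to a ten-membered Z alkene beside two trisubstituted alkenes, with ring strain and oligomerisation. The C8 radical is β to the C9 acyloxy group (1,2-acyloxy shift) and sits in a ring with other alkenes. The last step must oxidise one ether CH2 in the presence of several other allylic positions and the doubly allylic C6–H.
- Comparison: structurally it builds the lactone carbons late on a preformed ring, whereas the chosen plan draws C11–C13 and C7 from the chiral pool. Mechanistically it is a radical chain at ambient temperature against a 480 °C diradical cycloreversion; on mildness, and on setting C7 and C8 in one event, Alternative 1 is the better of the two. On step economy it is the weaker, because the metathesis substrate with C6, C9 and both trisubstituted alkenes needs a long acyclic sequence and the final oxidation is unselective by design.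

Alternative 2: The cut is C5–C6 together with the C4–CH3 bond. In the forward step Ni(cod)2 (zerovalent nickel) with an N-heterocyclic carbene couples a terminal alkyne (C5) with the C6 aldehyde through an oxanickelacycle. Me2Zn methylates nickel, and reductive elimination places the methyl on C4 syn to the new C5–C6 bond. This closes the ring as the E allylic alcohol A2.
- In its favour: ring, E-C4=C5, the C15 methyl and the C6 carbinol arise together, and the alkene geometry follows from syn addition.
- Against it here: closing a ten-membered ring through an organometallic intermediate is strained. The C6 configuration (syn to the C7 arm) rests on 1,2-induction of unknown sense. Simple reductive coupling competes with methyl transfer. The acyclic ynal must already hold the Z-C1=C10 alkene and the C7–C8–C9 triad. After closure, lactonisation, α-methylenation, removal of the p-methoxybenzyl group, acylation and desilylation remain.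
- Comparison: on control of the C4=C5 geometry it is the better plan (mechanistic syn addition against a conformational preference of a diyl). On the absence of a high-temperature step it is also better. On step economy it is clearly longer, and it leaves C6 to substrate control where the chosen plan sets C6 by an SN2 inversion on a six-membered ring.

Alternative 3: The cut is C9–C10. In the forward step CrCl2 (divalent chromium) with catalytic NiCl2 converts a Z alkenyl iodide into the C10 alkenylchromium species, which adds to the C9 aldehyde and closes the ring onto a preformed methylene lactone, giving A3.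
- In its favour: the alkenyl geometry is retained, the reagent tolerates the lactone and silyl ether, and A3 is two steps from 26 (acylation with 6, desilylation). The C9 hydroxyl appears free exactly where the acyl group goes. On brevity of the endgame it is the better plan.
- Against it here: the C9 configuration in the addition to an α-silyloxy aldehyde is uncertain within a forming medium ring. The α-silyloxy aldehyde can epimerise at C8. The open-chain precursor must carry the cis-fused methylene lactone, the C6–C8 centres, the E-C4=C5 alkene and the Z iodide, so the Michael acceptor is exposed through much of a long synthesis. The closure needs high dilution and a large excess of chromium salt.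
- Comparison: both ring alkenes are fixed before closure, which is equal to or better than the chosen plan on geometric security. The chosen plan is shorter overall and keeps the methylene lactone out of the route until the penultimate step. Mechanistically a polar organometallic addition is weighed against a unimolecular thermal fragmentation whose only reagent is heat.

Key step: step 15

Assumption: the SMILES is read as the cis-fused 12,6-lactone (6S,7R,8R,9R) with a (2S,3S)-epoxyangelate on O9; germacrane numbering is used for all ring compounds, and "syn/anti" refer to the faces of the carbocycle.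

## Route

Step 1
Reactants: 1 methylenecyclobutane
Product: 2 1-methylcyclobut-1-ene
Conditions: KOtBu (0.2 equiv), DMSO, 25 °C; spinning-band distillation
Reagents that add atoms: none
Why: Base-catalysed prototropic alkene isomerisation through the allyl anion; the endocyclic trisubstituted isomer is the more stable one and is separated from residual 1 by fractional distillation.

Step 2
Reactants: 3 angelic acid
Product: 4 (2Z)-2-methylbut-2-en-1-ol
Conditions: LiAlH4, Et2O, 0 °C; aq. NaOH work-up
Reagents that add atoms: none
Why: Hydride reduction of the carboxylate to the primary allylic alcohol; at 0 °C in ether the trisubstituted alkene is neither reduced nor isomerised, so the Z geometry is carried over.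

Step 3
Reactants: 4 (2Z)-2-methylbut-2-en-1-ol
Product: 5 [(2R,3S)-2,3-dimethyloxiran-2-yl]methanol
Conditions: Ti(OiPr)4 (10 mol %), D-(−)-diethyl tartrate (12 mol %), t-BuOOH, 4 Å molecular sieves, CH2Cl2, −20 °C; non-aqueous work-up
Reagents that add atoms: tert-butyl hydroperoxide, CC(C)(C)OO
Why: Katsuki–Sharpless asymmetric epoxidation; the D-(−)-tartrate delivers oxygen to the face that gives the 2R epoxy alcohol, and the Z geometry becomes the cis relationship of CH2OH and the C3 methyl (3S).

Step 4
Reactants: 5 [(2R,3S)-2,3-dimethyloxiran-2-yl]methanol
Product: 6 (2S,3S)-2,3-dimethyloxirane-2-carboxylic acid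
Conditions: RuCl3 (2 mol %), NaIO4, MeCN–EtOAc–H2O, 0 °C → rt
Reagents that add atoms: water, O (the new carboxyl oxygen enters through the aldehyde hydrate; NaIO4, [Na+].[O-]I(=O)(=O)=O, is the terminal oxidant)
Why: RuO4 oxidation (Sharpless conditions) of the primary alcohol through the aldehyde hydrate to the acid; the epoxide is inert and both centres are untouched (2R becomes 2S only through the change of priorities).

Step 5
Reactants: 7 (S)-carvone
Product: 8 (5S)-5-(3-chloroprop-1-en-2-yl)-2-methylcyclohex-2-en-1-one
Conditions: Ca(OCl)2, solid CO2, CH2Cl2–H2O, 0 °C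
Reagents that add atoms: calcium hypochlorite, [Ca+2].[O-]Cl.[O-]Cl
Why: Ene-type allylic chlorination by HOCl on the electron-rich 1,1-disubstituted alkene with shift of the double bond; the electron-poor enone alkene does not react and the C7 stereocentre is untouched.

Step 6
Reactants: 8 (5S)-5-(3-chloroprop-1-en-2-yl)-2-methylcyclohex-2-en-1-one
Product: 9 2-[(1S)-4-methyl-5-oxocyclohex-3-en-1-yl]prop-2-en-1-yl acetate
Conditions: KOAc, NaI (cat.), DMF, 50 °C
Reagents that add atoms: potassium acetate, CC(=O)[O-].[K+]
Why: SN2 displacement of the primary allylic chloride by acetate under iodide catalysis; SN2′ attack would give the same product, and the acetate caps O12 until step 10.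

Step 7
Reactants: 9 2-[(1S)-4-methyl-5-oxocyclohex-3-en-1-yl]prop-2-en-1-yl acetate
Product: 10 2-[(1R)-5-{[tert-butyl(dimethyl)silyl]oxy}-4-methylcyclohexa-2,4-dien-1-yl]prop-2-en-1-yl acetate
Conditions: TBSOTf, Et3N, CH2Cl2, 0 °C → rt
Reagents that add atoms: tert-butyldimethylsilyl trifluoromethanesulfonate, CC(C)(C)[Si](C)(C)OS(=O)(=O)C(F)(F)F
Why: Soft enolisation (silyl triflate/amine) under equilibrating conditions gives the linearly conjugated 1-silyloxy-1,3-diene by loss of a γ-proton from C6; the acetate is not enolised at this temperature.

Step 8
Reactants: 10 2-[(1R)-5-{[tert-butyl(dimethyl)silyl]oxy}-4-methylcyclohexa-2,4-dien-1-yl]prop-2-en-1-yl acetate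
Product: 12 2-[(1S,2R)-2-hydroxy-4-methyl-5-oxocyclohex-3-en-1-yl]prop-2-en-1-yl acetate (hydroxyl trans to the side chain), via silyloxy diene epoxide 11 (not isolated)
Conditions: dimethyldioxirane (acetone), CH2Cl2, −78 → −30 °C; then AcOH, THF–H2O, 0 °C
Reagents that add atoms: dimethyldioxirane, CC1(C)OO1
Why: Vinylogous Rubottom oxidation: the dioxirane epoxidises the terminal C5=C6 bond of the silyloxy diene anti to the C7 side chain, and mild acid opens 11 with loss of silanol to the γ-hydroxy enone, so the new C6–O bond is trans to the side chain (6R).

Step 9
Reactants: 12 2-[(1S,2R)-2-hydroxy-4-methyl-5-oxocyclohex-3-en-1-yl]prop-2-en-1-yl acetate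
Product: 13 (1S,6S)-6-[3-(acetyloxy)prop-1-en-2-yl]-3-methyl-4-oxocyclohex-2-en-1-yl 4-nitrobenzoate (ester cis to the side chain)
Conditions: 4-nitrobenzoic acid, PPh3, DIAD, THF, 0 °C
Reagents that add atoms: 4-nitrobenzoic acid, OC(=O)c1ccc(cc1)[N+](=O)[O-]
Why: Mitsunobu inversion: the alkoxyphosphonium ion at C6 is displaced by the carboxylate with SN2 inversion to the 6S ester; SN2′ attack is blocked by the fully substituted α-carbon, and the C7–H, syn to the leaving group, disfavours E2 elimination.

Step 10
Reactants: 13 (1S,6S)-6-[3-(acetyloxy)prop-1-en-2-yl]-3-methyl-4-oxocyclohex-2-en-1-yl 4-nitrobenzoate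
Product: 14 (4S,5S)-4-hydroxy-5-(3-hydroxyprop-1-en-2-yl)-2-methylcyclohex-2-en-1-one
Conditions: K2CO3 (cat.), MeOH, 0 °C
Reagents that add atoms: none
Why: Base-catalysed transesterification removes the 4-nitrobenzoate and the acetate in one operation under conditions too mild to enolise the γ-position of the enone.

Step 11
Reactants: 14 (4S,5S)-4-hydroxy-5-(3-hydroxyprop-1-en-2-yl)-2-methylcyclohex-2-en-1-one
Product: 15 (4S,5S)-2-methyl-4-[(triethylsilyl)oxy]-5-{3-[(triethylsilyl)oxy]prop-1-en-2-yl}cyclohex-2-en-1-one
Conditions: Et3SiCl, imidazole, CH2Cl2, 0 °C
Reagents that add atoms: chlorotriethylsilane, CC[Si](Cl)(CC)CC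
Why: Silylation of both hydroxyls as triethylsilyl ethers, chosen so that O6 and O12 can later be freed together in the presence of a more robust silyl ether on O8.

Step 12
Reactants: 15 (4S,5S)-2-methyl-4-[(triethylsilyl)oxy]-5-{3-[(triethylsilyl)oxy]prop-1-en-2-yl}cyclohex-2-en-1-one; 2 1-methylcyclobut-1-ene
Product: 16 cis,anti,cis-2,6-dimethyl-10-[(triethylsilyl)oxy]-9-{3-[(triethylsilyl)oxy]prop-1-en-2-yl}tricyclo[4.4.0.0^2,5]decan-7-one (9- and 10-substituents cis to each other; both four-membered rings on the opposite face of the six-membered ring)
Conditions: hν (350 nm, Pyrex), 2 (10 equiv), CH2Cl2, −40 °C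
Reagents that add atoms: none
Why: Enone–alkene [2+2] photocycloaddition through the enone triplet and a 1,4-biradical; the donor-substituted alkene carbon bonds to the β-carbon C5 (head-to-tail, which also avoids two adjacent quaternary carbons), the four-membered ring of 2 forces cis fusion on its own side, addition occurs anti to the silyloxy group and side chain that share one face, and the anti orientation of the outer ring is the less crowded one.

Step 13
Reactants: 16 cis,anti,cis tricyclic ketone
Product: 17 8-hydroxy derivative of 16 (hydroxyl trans to the C9 side chain of the tricycle; germacrane O8 anti to C11)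
Conditions: KN(SiMe3)2, THF, −78 °C; then 2-(phenylsulfonyl)-3-phenyloxaziridine, −78 °C; aq. NH4Cl
Reagents that add atoms: 2-(phenylsulfonyl)-3-phenyloxaziridine, O=S(=O)(c1ccccc1)N1OC1c1ccccc1
Why: Davis oxidation of the only possible enolate (C10 is quaternary); the oxaziridine approaches C8 anti to the adjacent C7 side chain and to the 1,3-related C6 silyloxy group, which sets the C8 configuration of 26 on a rigid ring.

Step 14
Reactants: 17 8-hydroxy tricyclic ketone
Product: 18 8-{[tert-butyl(dimethyl)silyl]oxy} derivative of 16 (precursor of the key step)
Conditions: TBSOTf, 2,6-lutidine, CH2Cl2, −78 → 0 °C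
Reagents that add atoms: tert-butyldimethylsilyl trifluoromethanesulfonate, CC(C)(C)[Si](C)(C)OS(=O)(=O)C(F)(F)F
Why: Silyl triflate with a hindered base silylates the secondary α-ketol at low temperature faster than the ketone is enolised; this silyl ether survives the later fluoride cleavage of the two triethylsilyl ethers.

Step 15
Reactants: 18 tris-silylated cis,anti,cis tricyclic ketone
Product: 19 (2Z,6E)-10-{[tert-butyl(dimethyl)silyl]oxy}-2,6-dimethyl-8-[(triethylsilyl)oxy]-9-{3-[(triethylsilyl)oxy]prop-1-en-2-yl}cyclodeca-2,6-dien-1-one (germacra-1(10)Z,4E-dien-9-one; O6 syn and O8 anti to C11)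
Conditions: flash vacuum thermolysis, base-washed silylated quartz tube, 480 °C, 10^-3 mbar, contact time of milliseconds, trap at −196 °C
Reagents that add atoms: none
Why: Homolysis of the strained central C1–C4 bond of the bicyclo[2.2.0]hexane gives a boat cyclohexane-1,4-diyl that relaxes to a chair, in which the C5–C10 bond is aligned with both radical p orbitals and breaks to give the C1=C10 and C4=C5 π bonds (formally a σ2s+σ2a cycloreversion). The closest known reaction type is the thermolysis of cis,anti,cis-tricyclo[4.4.0.0^2,5]decanones from enone–cyclobutene photoadducts to Z,E-cyclodeca-1,5-dienes. The ten-membered ring is not closed by bond formation but unveiled when the bond shared by the six- and four-membered rings is cut, so no closure mode or entropic penalty applies. No stereocentre is formed: C6, C7 and C8 are spectators and the four cyclobutane centres vanish, so the facial sense of step 12 is immaterial. Alkene geometry is set in the chair diyl: the conformer with C9 axial and C6 and C14 equatorial has a single axial carbon substituent and gives Z-C1=C10 and E-C4=C5, whereas the other chair needs C6 and C14 both axial. Scission of C5–C10 is preferred over C2–C3 because it is the more substituted bond and its cleavage puts C1=C10 into conjugation with the C9 carbonyl. The step must stop before 19 undergoes Cope rearrangement to the divinylcyclohexane isomer; high temperature and very short contact favour the high-entropy homolysis over the ordered Cope transition state, and a Z,E-diene rearranges less readily than an E,E-diene.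

Step 16
Reactants: 19 germacradienone
Product: 20 C9 alcohol of 19 (carbinol oxygen anti to the neighbouring O8; 9R as in 26)
Conditions: i-Bu2AlH, CH2Cl2, −78 °C; aq. KNaC4H4O6
Reagents that add atoms: none
Why: 1,2-Reduction of the enone by an aluminium hydride; with the non-chelating silyloxy group turned away from the carbonyl dipole (Felkin–Anh/Cornforth) hydride adds from the periphery of the ring on the side of H8, giving the threo 8,9 relationship.

Step 17
Reactants: 20 C9 alcohol; 6 (2S,3S)-2,3-dimethyloxirane-2-carboxylic acid
Product: 21 C9 (2S,3S)-2,3-dimethyloxirane-2-carboxylate of 20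
Conditions: 6, 2,4,6-trichlorobenzoyl chloride, Et3N, THF, rt; then 20, DMAP, toluene, 40 °C
Reagents that add atoms: none
Why: Yamaguchi esterification: the mixed 2,4,6-trichlorobenzoic anhydride of 6 is opened by DMAP to the acylpyridinium ion, which acylates the hindered allylic alcohol without touching the epoxide or any stereocentre.

Step 18
Reactants: 21 fully protected ester
Product: 22 6,12-diol (O8 still silylated)
Conditions: HF·pyridine, pyridine, THF, 0 °C
Reagents that add atoms: none
Why: Buffered fluoride cleaves the primary and the allylic secondary triethylsilyl ethers much faster than the hindered tert-butyldimethylsilyl ether on C8; the medium is too weakly acidic for transannular cyclisation or epoxide opening.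

Step 19
Reactants: 22 6,12-diol
Product: 25 8-O-(tert-butyldimethylsilyl) derivative of 26 (cis-fused α-methylene-γ-lactone closed), via hydroxy enal 23 (not isolated), via lactol 24 (not isolated)
Conditions: TEMPO (20 mol %), PhI(OAc)2, CH2Cl2, rt
Reagents that add atoms: none
Why: Oxoammonium oxidation selective for the primary allylic alcohol gives enal 23, the syn O6 hydroxyl closes to the five-membered lactol 24, and a second oxidation gives the lactone; the secondary C6 carbinol itself is oxidised far more slowly, and O8 is masked so that no 12,8-lactone can form.

Step 20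
Reactants: 25 8-O-silyl lactone
Product: 26 target germacranolide (6S,7R,8R,9R; ester 2S,3S)
Conditions: HF·pyridine, THF, 0 °C → rt
Reagents that add atoms: none
Why: Fluoride cleavage of the last silyl ether under weakly acidic, non-nucleophilic conditions, which avoids conjugate addition to the methylene lactone and acyl migration from O9 to O8.

## Compound list

1 | methylenecyclobutane | C=C1CCC1 | starting material
2 | 1-methylcyclobut-1-ene | CC1=CCC1 | intermediate
3 | angelic acid, (2Z)-2-methylbut-2-enoic acid | C/C=C(/C)C(=O)O | starting material
4 | (2Z)-2-methylbut-2-en-1-ol | C/C=C(/C)CO | intermediate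
5 | [(2R,3S)-2,3-dimethyloxiran-2-yl]methanol | OC[C@@]1(C)O[C@H]1C | intermediate
6 | (2S,3S)-2,3-dimethyloxirane-2-carboxylic acid | OC(=O)[C@@]1(C)O[C@H]1C | intermediate
7 | (S)-carvone | C=C(C)[C@H]1CC=C(C)C(=O)C1 | starting material
8 | (5S)-5-(3-chloroprop-1-en-2-yl)-2-methylcyclohex-2-en-1-one | C=C(CCl)[C@H]1CC=C(C)C(=O)C1 | intermediate
9 | 2-[(1S)-4-methyl-5-oxocyclohex-3-en-1-yl]prop-2-en-1-yl acetate | C=C(COC(C)=O)[C@H]1CC=C(C)C(=O)C1 | intermediate
10 | 2-[(1R)-5-{[tert-butyl(dimethyl)silyl]oxy}-4-methylcyclohexa-2,4-dien-1-yl]prop-2-en-1-yl acetate | C=C(COC(C)=O)[C@H]1C=CC(C)=C(O[Si](C)(C)C(C)(C)C)C1 | intermediate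
11 | epoxide of 10 at the disubstituted ring alkene, oxirane anti to the side chain | C=C(COC(C)=O)[C@@H]1CC(O[Si](C)(C)C(C)(C)C)=C(C)[C@H]2O[C@H]21 | intermediate (not isolated)
12 | 2-[(1S,2R)-2-hydroxy-4-methyl-5-oxocyclohex-3-en-1-yl]prop-2-en-1-yl acetate | C=C(COC(C)=O)[C@@H]1CC(=O)C(C)=C[C@H]1O | intermediate
13 | (1S,6S)-6-[3-(acetyloxy)prop-1-en-2-yl]-3-methyl-4-oxocyclohex-2-en-1-yl 4-nitrobenzoate | C=C(COC(C)=O)[C@@H]1CC(=O)C(C)=C[C@@H]1OC(=O)c2ccc(cc2)[N+](=O)[O-] | intermediate
14 | (4S,5S)-4-hydroxy-5-(3-hydroxyprop-1-en-2-yl)-2-methylcyclohex-2-en-1-one | C=C(CO)[C@@H]1CC(=O)C(C)=C[C@@H]1O | intermediate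
15 | (4S,5S)-2-methyl-4-[(triethylsilyl)oxy]-5-{3-[(triethylsilyl)oxy]prop-1-en-2-yl}cyclohex-2-en-1-one | C=C(CO[Si](CC)(CC)CC)[C@@H]1CC(=O)C(C)=C[C@@H]1O[Si](CC)(CC)CC | intermediate
16 | cis,anti,cis-2,6-dimethyl-10-[(triethylsilyl)oxy]-9-{3-[(triethylsilyl)oxy]prop-1-en-2-yl}tricyclo[4.4.0.0^2,5]decan-7-one | O=C1C[C@@H](C(=C)CO[Si](CC)(CC)CC)[C@@H](O[Si](CC)(CC)CC)[C@H]2[C@]1(C)[C@@H]3CC[C@]23C | intermediate
17 | 8-hydroxy derivative of 16, hydroxyl trans to the 9-substituent | O=C1[C@H](O)[C@@H](C(=C)CO[Si](CC)(CC)CC)[C@@H](O[Si](CC)(CC)CC)[C@H]2[C@]1(C)[C@@H]3CC[C@]23C | intermediate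
18 | 8-{[tert-butyl(dimethyl)silyl]oxy} derivative of 16 | O=C1[C@H](O[Si](C)(C)C(C)(C)C)[C@@H](C(=C)CO[Si](CC)(CC)CC)[C@@H](O[Si](CC)(CC)CC)[C@H]2[C@]1(C)[C@@H]3CC[C@]23C | intermediate
19 | (2Z,6E)-10-{[tert-butyl(dimethyl)silyl]oxy}-2,6-dimethyl-8-[(triethylsilyl)oxy]-9-{3-[(triethylsilyl)oxy]prop-1-en-2-yl}cyclodeca-2,6-dien-1-one | C=C(CO[Si](CC)(CC)CC)[C@H]1[C@@H](O[Si](CC)(CC)CC)/C=C(\C)CC/C=C(/C)C(=O)[C@@H]1O[Si](C)(C)C(C)(C)C | intermediate
20 | C9 alcohol of 19, threo to O8 | C=C(CO[Si](CC)(CC)CC)[C@H]1[C@@H](O[Si](CC)(CC)CC)/C=C(\C)CC/C=C(/C)[C@@H](O)[C@@H]1O[Si](C)(C)C(C)(C)C | intermediate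
21 | C9 (2S,3S)-2,3-dimethyloxirane-2-carboxylate of 20 | C=C(CO[Si](CC)(CC)CC)[C@H]1[C@@H](O[Si](CC)(CC)CC)/C=C(\C)CC/C=C(/C)[C@@H](OC(=O)[C@@]2(C)O[C@H]2C)[C@@H]1O[Si](C)(C)C(C)(C)C | intermediate
22 | 6,12-diol from 21, O8 silylated | C=C(CO)[C@H]1[C@@H](O)/C=C(\C)CC/C=C(/C)[C@@H](OC(=O)[C@@]2(C)O[C@H]2C)[C@@H]1O[Si](C)(C)C(C)(C)C | intermediate
23 | C12 aldehyde (2-substituted acrolein) with free C6 hydroxyl | C=C(C=O)[C@H]1[C@@H](O)/C=C(\C)CC/C=C(/C)[C@@H](OC(=O)[C@@]2(C)O[C@H]2C)[C@@H]1O[Si](C)(C)C(C)(C)C | intermediate (not isolated)
24 | 12,6-lactol, mixture of anomers | C=C1C(O)O[C@H]2/C=C(\C)CC/C=C(/C)[C@@H](OC(=O)[C@@]3(C)O[C@H]3C)[C@H](O[Si](C)(C)C(C)(C)C)[C@@H]12 | intermediate (not isolated)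
25 | 8-O-(tert-butyldimethylsilyl) derivative of 26 | C=C1C(=O)O[C@H]2/C=C(\C)CC/C=C(/C)[C@@H](OC(=O)[C@@]3(C)O[C@H]3C)[C@H](O[Si](C)(C)C(C)(C)C)[C@@H]12 | intermediate
26 | CNP0213766.2, (6S,7R,8R,9R)-8-hydroxy-9-[(2S,3S)-2,3-epoxy-2-methylbutanoyloxy]germacra-1(10)Z,4E,11(13)-trien-12,6-olide | C=C1C(=O)O[C@H]2/C=C(\C)CC/C=C(/C)[C@@H](OC(=O)[C@@]3(C)O[C@H]3C)[C@H](O)[C@@H]12 | target

## Step count and least certain steps

Total: 20 steps. Longest linear sequence: 16 steps (7 → 26, steps 5–20). Side branches: 1 step to 2 and 3 steps to 6.

Step 15 (key step). Most likely failure: the reaction runs on along the Cope surface to the divinylcyclohexane isomer, or the heavy tris-silyl substrate begins to react in the condensed phase while it is being evaporated, so that product is exposed to heat for much longer than the contact time in the hot zone. Fallback: thermolyse the lighter ketone 16 before C8 is oxygenated. It lacks the α-silyloxy group and volatilises at a lower bath temperature. Its product is the dienone F1. F1 is deprotonated at C8 with KN(SiMe3)2 at −78 °C (kinetic α′-enolate) and oxidised with the same oxaziridine, the reagent entering anti to the C7 side chain, to give the hydroxy dienone F2. Silylation with TBSOTf/2,6-lutidine returns the route at 19.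

Step 12. Most likely failure: erosion of head-to-tail and cis-fusion selectivity. The C6 silyloxy group crowds C5, the carbon that must bond to the methyl-bearing alkene carbon, and C10 is quaternary, so a trans-fused adduct could not be corrected by base. Fallback: change the order of events and irradiate the unprotected diol 14 with 2, so that C5 is flanked only by a small hydroxyl. The diol photoadduct F3 is then silylated on both hydroxyls with Et3SiCl/imidazole, which comes back to the route at 16.

Step 8. Most likely failure: the oxidant attacks the more substituted enol-ether double bond (oxygen ends on C10) or over-oxidises, because an epoxidising agent selects the most electron-rich π bond and not the diene terminus. Fallback: a [4+2] cycloaddition of singlet oxygen (O2, tetraphenylporphyrin, hν, CH2Cl2, −78 °C), which can only bridge the diene termini C9 and C6. It sets out from 10 and adds anti to the side chain to give the endoperoxide F4. Reduction of the O–O bond with PPh3 and collapse of the silyl hemiketal return the route at 12.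

Step 16. Most likely failure: poor facial selectivity at C9, because the conformers of the ten-membered ring need not present the carbonyl as the open-chain Felkin model assumes. Fallback: accept the other face. It sets out from 19, which is reduced to the epimeric alcohol F5, and F5 is esterified with 6 under Mitsunobu conditions (PPh3, DIAD, toluene, 0 °C), which inverts C9 and comes back to the route at 21.

Step 1. Most likely failure: incomplete isomerisation and co-distillation, so that residual exocyclic alkene 1 is carried into step 12 and intercepts the excited enone as spiro adducts. Fallback: make 2 by carbene ring expansion instead of equilibration. Commercial cyclopropyl methyl ketone is condensed with p-toluenesulfonohydrazide to the tosylhydrazone F6. F6 is decomposed with NaOMe in diglyme at 160–180 °C (Bamford–Stevens; the cyclopropylcarbene ring-expands), and 2 is distilled into a cold trap, where it rejoins the route.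

## Further compounds

F1 | step 15 | (2Z,6E)-2,6-dimethyl-8-[(triethylsilyl)oxy]-9-{3-[(triethylsilyl)oxy]prop-1-en-2-yl}cyclodeca-2,6-dien-1-one | C=C(CO[Si](CC)(CC)CC)[C@H]1[C@@H](O[Si](CC)(CC)CC)/C=C(\C)CC/C=C(/C)C(=O)C1
F2 | step 15 | 10-hydroxy derivative of F1 (germacrane O8 anti to C11) | C=C(CO[Si](CC)(CC)CC)[C@H]1[C@@H](O[Si](CC)(CC)CC)/C=C(\C)CC/C=C(/C)C(=O)[C@@H]1O
F3 | step 12 | cis,anti,cis-10-hydroxy-9-(3-hydroxyprop-1-en-2-yl)-2,6-dimethyltricyclo[4.4.0.0^2,5]decan-7-one | O=C1C[C@@H](C(=C)CO)[C@@H](O)[C@H]2[C@]1(C)[C@@H]3CC[C@]23C
F4 | step 8 | 2-(1-{[tert-butyl(dimethyl)silyl]oxy}-6-methyl-2,3-dioxabicyclo[2.2.2]oct-5-en-8-yl)prop-2-en-1-yl acetate, peroxide bridge anti to the side chain | C=C(COC(C)=O)[C@@H]1C[C@@]2(O[Si](C)(C)C(C)(C)C)OO[C@@H]1C=C2C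
F5 | step 16 | C9 epimer of 20 | C=C(CO[Si](CC)(CC)CC)[C@H]1[C@@H](O[Si](CC)(CC)CC)/C=C(\C)CC/C=C(/C)[C@H](O)[C@@H]1O[Si](C)(C)C(C)(C)C
F6 | step 1 | N'-(1-cyclopropylethylidene)-4-methylbenzenesulfonohydrazide | CC(=NNS(=O)(=O)c1ccc(C)cc1)C1CC1
A1 | alternative 1 | 12-deoxo-26, cis-fused 3-methylenetetrahydrofuran in place of the lactone | C=C1CO[C@H]2/C=C(\C)CC/C=C(/C)[C@@H](OC(=O)[C@@]3(C)O[C@H]3C)[C@H](O)[C@@H]12
A2 | alternative 2 | ten-membered C6 allylic alcohol with C9 p-methoxybenzyl ether, C8 silyl ether and C7 methyl acetate arm | COC(=O)C[C@H]1[C@@H](O)/C=C(\C)CC/C=C(/C)[C@@H](OCc2ccc(OC)cc2)[C@@H]1O[Si](C)(C)C(C)(C)C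
A3 | alternative 3 | 9-hydroxy-8-O-(tert-butyldimethylsilyl) methylene lactone | C=C1C(=O)O[C@H]2/C=C(\C)CC/C=C(/C)[C@@H](O)[C@H](O[Si](C)(C)C(C)(C)C)[C@@H]12
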